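A closed, stirred vessel at constant temperature starts with free monomer and pre-initiator, and chains begin, grow and shrink in it.

free monomer 0.10 M; pre-initiator 0.68 mM; time 1.0 min

    free monomer + initiator → living end + monomer in chains (k1 = 39 M⁻¹ s⁻¹)
    free monomer + living end → monomer in chains + living end, rate k2*[living end]*[free monomer] (k2 = 36 M⁻¹ s⁻¹)
    monomer in chains + living end → free monomer + living end, rate k3*[living end] as long as [monomer in chains] is above zero (k3 = 0.42 s⁻¹)
    pre-initiator → initiator (k4 = 0.0099 s⁻¹)

- the average divides the monomer in chains by the number of chains begun, living and dead together
- run time (flask): 1.0 min

- average number of monomer units in a chain (chains begun, living or dead) at 1.0 min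
- part of the free monomer that has reacted at 1.0 min

We count lifetimes. Growth removes free monomer with a lifetime equal to the inverse of its rate constant times the living ends, so we ask how many such lifetimes have passed. Take growth first, with the whole charge of pre-initiator counted as living ends from the start. That gives 1.47 lifetimes in 1.0 min, and 77.0% of the free monomer reacted.

Now add the release. By its own step, pre-initiator has a half-life of 1.2 min. Initiator, by step 1 at the charged free monomer, has a far shorter one of 0.18 s, so we let living ends follow the amount released, which we reckon at 0.305 mM at 1.0 min. The scheme has no step that ends a chain, so we count this amount as the chains begun. The area under the living ends equals the whole charge acting for 14.8 s of the 60 s. The count drops to 0.361. This is the lifetime count: the growth constant times the area under the living ends against time. The share reacted falls to 30.3%.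

Now add the back step. It also runs in proportion to the living ends, so it balances growth at a free monomer of 0.0117 M, the equilibrium monomer concentration. The count therefore acts on the excess above that floor. We get 26.8% reacted, and dividing the monomer in chains by the chains begun gives a length of 87.9.

The forecast gives 88 and 26.7%, holding that “the number of chains simply tracks that slow release”. The flask gives 88.5 and 26.8%.

At a count of 0.361, the flask keeps 73.2% of its free monomer at 1.00 min. The neighbouring flask is charged with 0.0012 M of pre-initiator and read at the same time. Its effective time stays 14.8 s, so we scale the count with the charge, to 0.638. With the same floor we reckon 41.6% reacted. We reckon its chains begun at 0.537 mM, and so a length of 77.5. The simulated neighbour shows 41.7% reacted and a length of 78.0.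

(Its constants are invented, and the outcome is calculated.)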